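The dihydrofuran ring (O1, C2, C3, C3a, C7a) is disconnected at O1–C2 and C3a–C3 into a resveratrol unit, which supplies the phenol oxygen and its ortho carbon, and a piceatannol unit, which supplies both olefin carbons. The feature exploited is the catechol ring on C2: as its ortho-quinone it makes the olefin a vinylogous acceptor, so C3 takes the resorcinol carbon and C2, then a para-quinone methide carbon para to the 4-oxygen, takes the phenol oxygen. One operation under a chiral phosphoric acid thus joins two acetate-masked stilbenes, closes the ring trans and sets both stereocenters; the precursor is an achiral stilbene ortho-quinone made in the flask.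

Key step: step 3

Assumption: one enantiomer of the phosphoric acid is taken to deliver the (2S,3S) series; the sense of induction cannot be predicted from precedent, and that enantiomer is assigned by a test reaction.

Step 1
Reactants: 1 resveratrol
Product: 2 (E)-4-[2-(3,5-dihydroxyphenyl)ethenyl]phenyl acetate (4′-O-acetylresveratrol)
Conditions: immobilised Candida antarctica lipase B, vinyl acetate (5 equiv), tert-amyl alcohol, 40 °C
Reagents that add atoms: vinyl acetate, C=COC(C)=O
Why: Lipase-catalysed regioselective transesterification; the enzyme should acylate the unhindered para-hydroxyl of the 4-hydroxystyryl ring and leave the two resorcinol hydroxyls free, and tautomerisation of the released vinyl alcohol makes the transfer irreversible; no stereocenter is formed.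

Step 2
Reactants: 3 piceatannol
Product: 6 (E)-5-[2-(3,4-dihydroxyphenyl)ethenyl]-1,3-phenylene diacetate, via catechol phenylboronate 4 (not isolated), via phenylboronate diacetate 5 (not isolated)
Conditions: PhB(OH)2 (1.05 equiv), 4 Å MS, THF, rt; Ac2O (2.1 equiv), pyridine, 0 °C; concentrate; pinacol (1.5 equiv), THF, rt
Reagents that add atoms: acetic anhydride, CC(=O)OC(C)=O
Why: Phenylboronic acid forms a cyclic five-membered boronate only with the 1,2-diol of the catechol, so the acetylation (nucleophilic acyl substitution) is confined to the two resorcinol hydroxyls, and transesterification of boron to pinacol then frees the catechol; no stereocenter is formed.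

Step 3
Reactants: 6 (E)-5-[2-(3,4-dihydroxyphenyl)ethenyl]-1,3-phenylene diacetate and 2 4′-O-acetylresveratrol
Product: 9 5-[(2S,3S)-4-[(E)-2-(4-acetoxyphenyl)ethenyl]-2-(3,4-dihydroxyphenyl)-6-hydroxy-2,3-dihydro-1-benzofuran-3-yl]-1,3-phenylene diacetate, via stilbene ortho-quinone 7 (not isolated), via para-quinone methide 8 (not isolated)
Conditions: 6, Ag2O (3 equiv), Na2SO4, CH2Cl2, −20 °C, filtered under Ar; added over 2 h to 2 (1.5 equiv), 3,3′-bis(2,4,6-triisopropylphenyl)-1,1′-binaphthyl-2,2′-diyl hydrogen phosphate (10 mol %, the enantiomer that furnishes the (2S,3S) product), 4 Å MS, CH2Cl2/tert-butyl methyl ether, −60 to −30 °C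
Reagents that add atoms: none
Why: Proposed new method: silver oxide Ag2O dehydrogenates the catechol of 6 to ortho-quinone 7, whose conjugate acid is the same cation as a two-electron-oxidised 4-hydroxystilbene, so the olefin carbon bearing the 3,5-diacetoxyphenyl ring is the terminus of a dienone and accepts the resorcinol carbon of 2 that lies between a hydroxyl and the styryl arm (C3a–C3, a vinylogous Friedel–Crafts 1,6-addition) to give para-quinone methide 8. The neighbouring phenol oxygen then adds to the methide carbon of 8 (O1–C2) in a 5-exo-trig oxa-conjugate addition that closes the dihydrofuran ring and restores the catechol, which drives the sequence. The closest known reaction types are the chiral phosphoric acid-catalysed 1,6-additions of naphthols and electron-rich phenols to para-quinone methides and the two-electron oxidative dimerisation of 4-hydroxystilbenes that gives the ε-viniferin connectivity. C3 is set in the C–C bond formation by the catalyst, which should hold the quinone carbonyl through P–OH and the attacking phenol through P=O and so expose one face of the olefin terminus, while C2 is set by the substrate, the oxygen adding anti to the C3 aryl group in a closure that is reversible under the acid and should end at the trans isomer. The step needs attack at the olefin terminus and not at a quinone ring carbon, C- before O-alkylation, reaction at the resorcinol carbon ortho to the styryl arm, and cross- over homo-coupling; the first three follow the preference of the oxidative dimerisation named above, and the last is secured by the acetates, which leave the resorcinol ring of 2 as the only nucleophile and 7 as the only electrophile.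

Step 4
Reactants: 9 scirpusin A triacetate
Product: 10 scirpusin A, 4-[(2S,3S)-3-(3,5-dihydroxyphenyl)-6-hydroxy-4-[(E)-2-(4-hydroxyphenyl)ethenyl]-2,3-dihydro-1-benzofuran-2-yl]benzene-1,2-diol
Conditions: N2H4·AcOH (6 equiv), THF/MeOH, 0 °C to rt, Ar
Reagents that add atoms: none
Why: Hydrazinolysis of the three aryl acetates (nucleophilic acyl substitution) under acetate buffering should free the phenols without forming phenoxides, so the catechol is not oxidised and the benzylic C2–O1 bond is not opened; C3 cannot epimerise and C2 stays trans.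

Compound list
1 | resveratrol, (E)-5-[2-(4-hydroxyphenyl)ethenyl]benzene-1,3-diol | Oc1ccc(/C=C/c2cc(O)cc(O)c2)cc1 | starting material
2 | (E)-4-[2-(3,5-dihydroxyphenyl)ethenyl]phenyl acetate (4′-O-acetylresveratrol) | CC(=O)Oc1ccc(/C=C/c2cc(O)cc(O)c2)cc1 | intermediate
3 | piceatannol, (E)-4-[2-(3,5-dihydroxyphenyl)ethenyl]benzene-1,2-diol | Oc1cc(O)cc(/C=C/c2ccc(O)c(O)c2)c1 | starting material
4 | (E)-5-[2-(2-phenyl-1,3,2-benzodioxaborol-5-yl)ethenyl]benzene-1,3-diol | Oc1cc(O)cc(/C=C/c2ccc3OB(c4ccccc4)Oc3c2)c1 | intermediate
5 | (E)-5-[2-(2-phenyl-1,3,2-benzodioxaborol-5-yl)ethenyl]-1,3-phenylene diacetate | CC(=O)Oc1cc(OC(C)=O)cc(/C=C/c2ccc3OB(c4ccccc4)Oc3c2)c1 | intermediate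
6 | (E)-5-[2-(3,4-dihydroxyphenyl)ethenyl]-1,3-phenylene diacetate (3′,5′-di-O-acetylpiceatannol) | CC(=O)Oc1cc(OC(C)=O)cc(/C=C/c2ccc(O)c(O)c2)c1 | intermediate
7 | (E)-5-[2-(3,4-dioxocyclohexa-1,5-dien-1-yl)ethenyl]-1,3-phenylene diacetate | CC(=O)Oc1cc(OC(C)=O)cc(/C=C/C2=CC(=O)C(=O)C=C2)c1 | intermediate
8 | 5-[(1S)-1-{2-[(E)-2-(4-acetoxyphenyl)ethenyl]-4,6-dihydroxyphenyl}-2-(3-hydroxy-4-oxocyclohexa-2,5-dien-1-ylidene)ethyl]-1,3-phenylene diacetate | CC(=O)Oc1ccc(/C=C/c2cc(O)cc(O)c2[C@H](c2cc(OC(C)=O)cc(OC(C)=O)c2)C=C2C=CC(=O)C(O)=C2)cc1 | intermediate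
9 | 5-[(2S,3S)-4-[(E)-2-(4-acetoxyphenyl)ethenyl]-2-(3,4-dihydroxyphenyl)-6-hydroxy-2,3-dihydro-1-benzofuran-3-yl]-1,3-phenylene diacetate (scirpusin A triacetate) | CC(=O)Oc1ccc(/C=C/c2cc(O)cc3c2[C@H](c2cc(OC(C)=O)cc(OC(C)=O)c2)[C@@H](c2ccc(O)c(O)c2)O3)cc1 | intermediate
10 | scirpusin A, (2S,3S), trans | Oc1ccc(/C=C/c2cc(O)cc3c2[C@H](c2cc(O)cc(O)c2)[C@@H](c2ccc(O)c(O)c2)O3)cc1 | target

Total step count: 4. Longest linear sequence: 3 steps (3 to 6 to 9 to 10).

Steps most likely to fail

Step 3 (Proposed new method). What may go wrong: addition of the resorcinol at a ring carbon of the quinone, self-condensation of the quinone or redox exchange between quinone and the catechol product, and weak facial control by the catalyst. Fallback: 6 and 2 are joined without a chiral catalyst by the two-electron oxidative coupling of a 4-hydroxystilbene with a resorcinol unit, the known reaction type that gives the ε-viniferin skeleton (Tl(NO3)3·3H2O, trivalent thallium, MeOH, −50 °C). This should give 9 as a racemate with its (2R,3R) antipode F1. Preparative HPLC on an amylose tris(3,5-dimethylphenylcarbamate) phase separates the two, and 9 rejoins the route at step 4.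

Step 2. What may go wrong: acetyl transfer onto the catechol oxygens, either by loss of the boron mask during acylation or by acyl migration after unmasking. Fallback: the diacetate is assembled convergently instead; this replaces starting material 3 by commercial 5-iodoresorcinol and 3,4-dihydroxybenzaldehyde and comes back to the route at 6.
- Acetylation of 5-iodoresorcinol (Ac2O, pyridine) gives 5-iodo-1,3-phenylene diacetate F2.
- Silylation of the aldehyde (TBSCl, imidazole, DMF) gives 3,4-bis(tert-butyldimethylsilyloxy)benzaldehyde F3.
- Wittig methylenation of F3 (Ph3PCH3Br, NaHMDS, THF) gives 3,4-bis(tert-butyldimethylsilyloxy)styrene F4.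
- A Mizoroki–Heck reaction of F2 with F4 (Pd(OAc)2, P(o-tol)3, Et3N, MeCN, 80 °C) gives (E)-5-{2-[3,4-bis(tert-butyldimethylsilyloxy)phenyl]ethenyl}-1,3-phenylene diacetate F5.
- Et3N·3HF in THF removes the two silyl ethers without touching the acetates and gives 6.

Step 4. What may go wrong: oxidation of the catechol and opening of the dihydrofuran ring through a quinone methide if phenoxides form during the deacetylation. Fallback: 9 is hydrolysed enzymatically at neutral pH instead of by a nitrogen nucleophile (porcine liver esterase, phosphate buffer pH 7/acetone, Ar, rt), which forms no phenoxide and gives 10 directly; no new compound is made.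

Further compounds
F1 | step 3 | 5-[(2R,3R)-4-[(E)-2-(4-acetoxyphenyl)ethenyl]-2-(3,4-dihydroxyphenyl)-6-hydroxy-2,3-dihydro-1-benzofuran-3-yl]-1,3-phenylene diacetate (antipode of 9) | CC(=O)Oc1ccc(/C=C/c2cc(O)cc3c2[C@@H](c2cc(OC(C)=O)cc(OC(C)=O)c2)[C@H](c2ccc(O)c(O)c2)O3)cc1
F2 | step 2 | 5-iodo-1,3-phenylene diacetate | CC(=O)Oc1cc(I)cc(OC(C)=O)c1
F3 | step 2 | 3,4-bis(tert-butyldimethylsilyloxy)benzaldehyde | CC(C)(C)[Si](C)(C)Oc1ccc(C=O)cc1O[Si](C)(C)C(C)(C)C
F4 | step 2 | 3,4-bis(tert-butyldimethylsilyloxy)styrene | C=Cc1ccc(O[Si](C)(C)C(C)(C)C)c(O[Si](C)(C)C(C)(C)C)c1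
F5 | step 2 | (E)-5-{2-[3,4-bis(tert-butyldimethylsilyloxy)phenyl]ethenyl}-1,3-phenylene diacetate | CC(=O)Oc1cc(OC(C)=O)cc(/C=C/c2ccc(O[Si](C)(C)C(C)(C)C)c(O[Si](C)(C)C(C)(C)C)c2)c1
F0 | step 4 | none | none
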